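The route rests on cutting the C5–O and C6–O bonds together. C5, the tertiary carbinol of the cyclopentenone ring, and C6, the neighbouring side-chain acetoxy carbon, are traced back to an exocyclic C5=C6 double bond. The key step exploits this vicinal C5/C6 dioxygenation, which lies directly beside the C4 carbinol stereocentre. One oxygen-atom transfer to the E-alkene of (4S)-4-silyloxy-5-tridecylidenecyclopent-2-enone, on the face away from the silyl ether, closes a spiro-oxirane and sets C5 and C6 at once. Invertive acetolysis at C6 then differentiates the two oxygens. The precursor is a flat cross-conjugated dienone with C4 as its only stereocentre. It comes in two steps from a commercial enantiopure 4-silyloxycyclopentenone and tridecanal.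

Key step: step 3

Remark on numbering and descriptors: C1 is the ring C=O, C2=C3 the ring alkene, C4 the ring secondary carbinol, C5 the ring tertiary carbinol and C6 the first side-chain carbon. Some CIP letters change along the route only because substituent priorities change. The purchased enone is R, yet the same untouched centre is 4S once C5 is substituted. C5 is R in the silyl ethers and S in the free diol.

Step 1
Reactants: 1 (R)-4-(tert-butyldimethylsilyloxy)cyclopent-2-en-1-one; 2 tridecanal
Product: 5 (4S,5R)-4-(tert-butyldimethylsilyloxy)-5-(1-hydroxytridecyl)cyclopent-2-en-1-one as a mixture of C6 epimers, via lithium dienolate 3 (not isolated), via lithium aldolate 4 (not isolated)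
Conditions: LDA (commercial solution), THF, −78 °C; then 2, −78 °C; AcOH quench at −78 °C
Reagents that add atoms: none
Why: Kinetic α′-deprotonation at C5 gives the cross-conjugated lithium dienolate, whose loss of silyloxide is held back at −78 °C because it would lead to an antiaromatic cyclopentadienone; its directed aldol addition should occur on the face opposite the C4 silyloxy group (side chain trans to it), and the C6 configuration does not matter because C5 and C6 both become sp2 in step 2.

Step 2
Reactants: 5 (4S,5R)-4-(tert-butyldimethylsilyloxy)-5-(1-hydroxytridecyl)cyclopent-2-en-1-one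
Product: 7 (4S,5E)-4-(tert-butyldimethylsilyloxy)-5-tridecylidenecyclopent-2-en-1-one, via mesylate 6 (not isolated)
Conditions: MsCl, Et3N (excess), CH2Cl2, 0 °C to rt; chromatography to remove any Z isomer
Reagents that add atoms: none
Why: Mesylation followed by E1cB elimination through the C5 enolate (aldol-condensation type dehydration) expels the far better leaving group mesylate and not the C4 silyloxide, and should favour the E-alkene with the chain turned away from the carbonyl oxygen; geometric purity is secured here because any Z isomer would end up as the C6 epimer.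

Step 3
Reactants: 7 (4S,5E)-4-(tert-butyldimethylsilyloxy)-5-tridecylidenecyclopent-2-en-1-one
Product: 8 (2R,3R,7S)-7-(tert-butyldimethylsilyloxy)-2-dodecyl-1-oxaspiro[2.4]hept-5-en-4-one (oxirane oxygen trans to the C4 silyloxy group; 5R,6R in route numbering)
Conditions: DMDO (acetone solution, excess, in portions), CH2Cl2, 0 °C to rt, dark
Reagents that add atoms: dimethyldioxirane, CC1(C)OO1
Why: The dioxirane hands one oxygen atom to the C5=C6 π bond through a concerted spiro transition state, so both C–O bonds form on the same face and the alkene geometry is copied into the oxirane. The closest known reaction type is the dioxirane epoxidation of α-alkylidene ketones and other enones, together with the anti-selective epoxidation of cyclic allylic silyl ethers. The three-membered ring is closed by this single [2+1] oxygen-atom addition, not by a stepwise cyclisation, and becomes spiro to the cyclopentenone at C5. C5 is controlled by the C4 silyloxy group, which covers its own face of the nearly planar ring and has no O–H to guide the oxidant by hydrogen bonding, so oxygen should enter trans to it; C6 is controlled by the E geometry, which keeps the dodecyl chain on the C4 side and gives the (6R)-oxirane carbon. Site selectivity is also needed: the electrophilic oxidant should prefer the trisubstituted exocyclic alkene to the disubstituted C2=C3 bond, which shares the same carbonyl but has one donor alkyl group fewer. The neutral, non-nucleophilic medium should leave the enone, the silyl ether and the sensitive epoxy ketone untouched.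

Step 4
Reactants: 8 (2R,3R,7S)-7-(tert-butyldimethylsilyloxy)-2-dodecyl-1-oxaspiro[2.4]hept-5-en-4-one
Product: 9 (1S)-1-[(1R,5S)-5-(tert-butyldimethylsilyloxy)-1-hydroxy-2-oxocyclopent-3-en-1-yl]tridecyl acetate
Conditions: AcOH, CsOAc (buffer), 55 °C
Reagents that add atoms: acetic acid, CC(=O)O
Why: This is the acetolysis (trans-opening) of an α,β-epoxy ketone: with the oxirane oxygen activated by acetic acid, acetate attacks in SN2 fashion at the secondary, carbonyl-remote C6 and not at the fully substituted C5, where positive charge next to the ketone is disfavoured, so C6 inverts from R to S, the C5–O bond keeps its configuration, and acetate and tertiary hydroxyl land directly on the correct oxygens.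

Step 5
Reactants: 9 (1S)-1-[(1R,5S)-5-(tert-butyldimethylsilyloxy)-1-hydroxy-2-oxocyclopent-3-en-1-yl]tridecyl acetate
Product: 10 (1S)-1-[(1S,5S)-1,5-dihydroxy-2-oxocyclopent-3-en-1-yl]tridecyl acetate (target, 4S,5S,6S in route numbering)
Conditions: HF·pyridine, pyridine, THF, 0 °C to rt (plastic vessel)
Reagents that add atoms: none
Why: Fluoride-driven Si–O cleavage under buffered, mildly acidic conditions (silyl ether deprotection) touches no stereocentre and avoids the alkoxides that could trigger acetyl migration from O6 to O4 or O5, retro-aldol cleavage or addition to the enone.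

Compound list
1 | (R)-4-(tert-butyldimethylsilyloxy)cyclopent-2-en-1-one | O=C1C=C[C@H](O[Si](C)(C)C(C)(C)C)C1 | starting material
2 | tridecanal | CCCCCCCCCCCCC=O | starting material
3 | lithium dienolate of 1 (C1–C5 enolate, C4 unchanged) | [Li+].[O-]C1=C[C@@H](O[Si](C)(C)C(C)(C)C)C=C1 | intermediate
4 | lithium aldolate (side chain trans to the silyloxy group, C6 epimers) | [Li+].CCCCCCCCCCCCC([O-])[C@H]1C(=O)C=C[C@@H]1O[Si](C)(C)C(C)(C)C | intermediate
5 | (4S,5R)-4-(tert-butyldimethylsilyloxy)-5-(1-hydroxytridecyl)cyclopent-2-en-1-one (C6 epimers) | CCCCCCCCCCCCC(O)[C@H]1C(=O)C=C[C@@H]1O[Si](C)(C)C(C)(C)C | intermediate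
6 | C6 methanesulfonate of 5 | CCCCCCCCCCCCC(OS(C)(=O)=O)[C@H]1C(=O)C=C[C@@H]1O[Si](C)(C)C(C)(C)C | intermediate
7 | (4S,5E)-4-(tert-butyldimethylsilyloxy)-5-tridecylidenecyclopent-2-en-1-one | CCCCCCCCCCCC/C=C1/C(=O)C=C[C@@H]1O[Si](C)(C)C(C)(C)C | intermediate
8 | (2R,3R,7S)-7-(tert-butyldimethylsilyloxy)-2-dodecyl-1-oxaspiro[2.4]hept-5-en-4-one | CCCCCCCCCCCC[C@H]1O[C@]12C(=O)C=C[C@@H]2O[Si](C)(C)C(C)(C)C | intermediate
9 | (1S)-1-[(1R,5S)-5-(tert-butyldimethylsilyloxy)-1-hydroxy-2-oxocyclopent-3-en-1-yl]tridecyl acetate | CCCCCCCCCCCC[C@H](OC(C)=O)[C@]1(O)C(=O)C=C[C@@H]1O[Si](C)(C)C(C)(C)C | intermediate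
10 | (1S)-1-[(1S,5S)-1,5-dihydroxy-2-oxocyclopent-3-en-1-yl]tridecyl acetate | CCCCCCCCCCCC[C@H](OC(C)=O)[C@]1(O)C(=O)C=C[C@@H]1O | target

Total step count: 5
Longest linear sequence: 5

Steps most likely to fail

**Step 3.** Oxygen transfer to the carbonyl-deactivated alkene may be slow. It may also stray to the C2=C3 bond, or show too little preference for the face opposite the silyl ether.

The fallback sets out from 7 and comes back at 8. It moves the oxidation to the alcohol oxidation level, where the alkene is more electron-rich and is shielded from both flanks.
- Luche reduction of 7 (NaBH4, CeCl3·7H2O, MeOH, −78 °C, hydride anti to the silyl ether) should give the cis-dienol F1.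
- TESCl and imidazole convert it into the bis-silyl ether F2, in which C1 and C4 both carry a silyloxy group on the same face.
- mCPBA with NaHCO3 in CH2Cl2 should epoxidise the trisubstituted exocyclic alkene from the open face to give the spiro-epoxide F3.
- PPTS in MeOH at 0 °C removes only the triethylsilyl group to give the epoxy alcohol F4.
- Buffered Dess–Martin oxidation restores the enone and delivers 8.

**Step 4.** The backside approach to C6 runs past the silyl ether and next to a fully substituted carbon, so the opening may be sluggish. Forcing it could bring C6–O ionisation with acyl shift and ring enlargement, erosion of the inversion, or premature silyl loss followed by acetyl migration.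

The fallback sets out from 8 and comes back at 9. It separates C–O bond formation from acylation.
- Catalytic HClO4 in THF–H2O at 0 °C lets the small nucleophile water, present in large excess, open the oxirane at C6 with inversion to give the (5R,6S)-diol F5.
- Ac2O in pyridine at 0 °C then acetylates the only secondary free hydroxyl (C5–OH is tertiary, O4 is silylated) to give 9.

**Step 1.** The dienolate may lose silyloxide. Proton transfer to the dienolate may set off self-condensation of the aldehyde, or the aldolate may revert on work-up.

The fallback sets out from 2 and comes back at 7. It builds the ring skeleton from a fulvene, at the price of a resolution that uses only one enantiomer.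
- Cyclopentadiene F6, freshly cracked from commercial dicyclopentadiene, condenses with 2 (pyrrolidine, MeOH, 0 °C to rt) to give 6-dodecylfulvene F7.
- Sensitised photooxygenation (O2, tetraphenylporphyrin, hν, CH2Cl2, −78 °C) adds singlet oxygen across the ring diene to give the bicyclic endoperoxide F8.
- F8 is kept cold and treated with Et3N. Kornblum–DeLaMare fragmentation, by removal of the more accessible bridgehead hydrogen remote from the chain, should give the racemic E-hydroxy dienone F9.
- Lipase-catalysed acetylation with vinyl acetate in MTBE follows. By the empirical size rule for secondary alcohols, it is expected to leave the (4S)-alcohol F10 and to convert its antipode into the (4R)-acetate F11, which is separated.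
- TBSCl and imidazole in DMF turn F10 into 7.

Further compounds
F1 | step 3 | (1R,4S)-4-(tert-butyldimethylsilyloxy)-5-tridecylidenecyclopent-2-en-1-ol, C1–OH cis to the silyloxy group, alkene geometry retained | CCCCCCCCCCCC/C=C1/[C@H](O)C=C[C@@H]1O[Si](C)(C)C(C)(C)C
F2 | step 3 | C1 triethylsilyl ether of F1 | CCCCCCCCCCCC/C=C1/[C@H](O[Si](CC)(CC)CC)C=C[C@@H]1O[Si](C)(C)C(C)(C)C
F3 | step 3 | spiro-epoxide of F2, oxirane oxygen trans to both silyloxy groups | CCCCCCCCCCCC[C@H]1O[C@]12[C@H](O[Si](CC)(CC)CC)C=C[C@@H]2O[Si](C)(C)C(C)(C)C
F4 | step 3 | epoxy alcohol from selective removal of the triethylsilyl group of F3 | CCCCCCCCCCCC[C@H]1O[C@]12[C@H](O)C=C[C@@H]2O[Si](C)(C)C(C)(C)C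
F5 | step 4 | (4S,5R)-4-(tert-butyldimethylsilyloxy)-5-hydroxy-5-[(1S)-1-hydroxytridecyl]cyclopent-2-en-1-one | CCCCCCCCCCCC[C@H](O)[C@]1(O)C(=O)C=C[C@@H]1O[Si](C)(C)C(C)(C)C
F6 | step 1 | cyclopentadiene | C1C=CC=C1
F7 | step 1 | 6-dodecylfulvene | CCCCCCCCCCCCC=C1C=CC=C1
F8 | step 1 | 7-tridecylidene-2,3-dioxabicyclo[2.2.1]hept-5-ene (racemic) | CCCCCCCCCCCCC=C1C2C=CC1OO2
F9 | step 1 | (5E)-4-hydroxy-5-tridecylidenecyclopent-2-en-1-one (racemic) | CCCCCCCCCCCC/C=C1/C(=O)C=CC1O
F10 | step 1 | (4S,5E)-4-hydroxy-5-tridecylidenecyclopent-2-en-1-one | CCCCCCCCCCCC/C=C1/C(=O)C=C[C@@H]1O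
F11 | step 1 | (4R,5E)-4-acetoxy-5-tridecylidenecyclopent-2-en-1-one | CCCCCCCCCCCC/C=C1/C(=O)C=C[C@H]1OC(C)=O
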